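**Retrosynthetic overview** (chromene numbering O1, C2–C8a; side chain C1'–C13')

1. The target 30 is cut at C2'–C3' (B-alkyl Suzuki coupling) into the iodoethyl chromene 20 and the E-iodoalkene 26; 26 comes from geranial, with C6' set by asymmetric propargylation.
2. The plan rests on the benzene ring: its six carbons are read as three alkynes, C8a–C8 (a 1-propynyl ether on O1 that brings the C8 methyl), C4a–C5 (a terminal alkyne on C4) and C6–C7 (an ethynylboronate, boron standing for the C6 hydroxyl), with O1–C2–C3–C4 as tether.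
3. A 1-alkynyl ether on an allylic oxygen would undergo a [3,3] shift to a ketene far below room temperature, so C2 carries no alkenyl group at the cycloaddition stage. C3–C4 is held as CH2–CH(OMe) and the C3=C4 bond is released later by loss of methanol; the C1'–C2' arm is a trityloxyethyl group.
4. C2 (R) is taken unchanged from (R)-mevalonolactone (carbonyl carbon → C4, CH2CH2O arm → C1'–C2', tertiary OH → O1). The ynol ether is built on the alkoxide, so no bond at C2 is ever broken.
5. Ring order: benzene and pyran rings close together in step 7; the chromene double bond follows in step 12.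

Key step: step 7

Remark 1: the carbinol carbon made in step 2 (later C4) is carried as a mixture of epimers until it becomes sp2 in step 12; names and SMILES leave it undefined.
Remark 2: geranial is taken as the pure E aldehyde.
Remark 3: the sense of induction of the chiral acid in step 13 is assumed by analogy with aryl and alkenyl aldehydes; the antipodal acid would be used if the sense proves opposite.

**Route**

Step 1
Reactants: 1 (R)-mevalonolactone
Product: 2 (4R)-4-methyloxane-2,4-diol (lactol, C2 epimers)
Conditions: i-Bu2AlH (2.2 equiv), CH2Cl2/THF, −78 °C; aq. potassium sodium tartrate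
Reagents that add atoms: none
Why: Half-reduction of a lactone to the lactol with i-Bu2AlH at −78 °C is standard because the tetrahedral aluminium acetal persists until work-up; the tertiary hydroxyl only uses up one hydride and the stereocentre (the future C2) is not touched.

Step 2
Reactants: 2 (4R)-4-methyloxane-2,4-diol; 3 (triisopropylsilyl)acetylene
Product: 5 (5R)-5-methyl-1-(triisopropylsilyl)hept-1-yne-3,5,7-triol (C3 epimers), via alkynylmagnesium bromide 4 (not isolated)
Conditions: 3 (4.2 equiv), EtMgBr (4.0 equiv), THF, 0 → 40 °C; then 2, 0 °C → rt; aq. NH4Cl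
Reagents that add atoms: none
Why: Alkynyl Grignard addition to the open hydroxy-aldehyde form of a lactol (two equivalents act as base for the two hydroxyls, a third adds) gives the propargylic carbinol; the new carbinol centre (future C4) forms without control, which does not matter because it becomes sp2 in step 12.

Step 3
Reactants: 5 (5R)-5-methyl-1-(triisopropylsilyl)hept-1-yne-3,5,7-triol
Product: 6 (5R)-5-methyl-1-(triisopropylsilyl)-7-(trityloxy)hept-1-yne-3,5-diol
Conditions: TrCl (1.1 equiv), Et3N, DMAP (cat.), CH2Cl2, 0 °C → rt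
Reagents that add atoms: trityl chloride, ClC(c1ccccc1)(c1ccccc1)c1ccccc1
Why: Tritylation is selective for the primary hydroxyl over the secondary propargylic and tertiary ones, and a trityl ether, unlike a silyl ether, cannot migrate to a neighbouring alkoxide in steps 4 and 5.

Step 4
Reactants: 6 (5R)-5-methyl-1-(triisopropylsilyl)-7-(trityloxy)hept-1-yne-3,5-diol
Product: 7 (3R)-5-methoxy-3-methyl-7-(triisopropylsilyl)-1-(trityloxy)hept-6-yn-3-ol
Conditions: NaH (1.05 equiv), MeI (1.2 equiv), THF, 0 °C
Reagents that add atoms: iodomethane, CI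
Why: Williamson methylation with one equivalent of base goes to the more acidic and far less hindered secondary propargylic alkoxide and leaves the tertiary hydroxyl free; the methyl ether is inert to base, fluoride and ruthenium and later serves as the leaving group at C4.

Step 5
Reactants: 7 (3R)-5-methoxy-3-methyl-7-(triisopropylsilyl)-1-(trityloxy)hept-6-yn-3-ol; 8 trichloroethylene
Product: 12 (3R)-5-methoxy-3-methyl-3-(prop-1-yn-1-yloxy)-7-(triisopropylsilyl)-1-(trityloxy)hept-6-yne, via dichloroacetylene 9 (not isolated), via dichlorovinyl ether 10 (not isolated), via lithium alkynyl ether 11 (not isolated)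
Conditions: KH (2.2 equiv), THF, 0 °C; 8 (1.2 equiv), −50 °C → rt; n-BuLi (2.5 equiv), −78 → −40 °C; MeI, HMPA, −78 °C → rt
Reagents that add atoms: iodomethane, CI
Why: Greene ynol ether synthesis: the potassium alkoxide adds anti to dichloroacetylene (made in the flask from 8 and KH) to give the E-dichlorovinyl ether, n-BuLi effects dehydrochlorination and chlorine–lithium exchange, and the lithium alkynyl ether is C-methylated by MeI in HMPA; O1–C8a is thus made on the alkoxide so the configuration at C2 stays that of 1, and the triisopropylsilyl cap keeps the other alkyne from being metalated and methylated.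

Step 6
Reactants: 12 (3R)-5-methoxy-3-methyl-3-(prop-1-yn-1-yloxy)-7-(triisopropylsilyl)-1-(trityloxy)hept-6-yne
Product: 13 (3R)-5-methoxy-3-methyl-3-(prop-1-yn-1-yloxy)-1-(trityloxy)hept-6-yne
Conditions: Bu4NF (1.5 equiv), THF, 0 °C → rt; Et3N-deactivated silica, product stored cold
Reagents that add atoms: none
Why: Fluoride-induced protodesilylation of the alkynylsilane leaves trityl ether, methyl ether and the base-stable ynol ether untouched; the product is handled cold and acid-free because tertiary 1-alkynyl ethers hydrate with acid and lose a ketene (retro-ene) on warming.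

Step 7
Reactants: 13 (3R)-5-methoxy-3-methyl-3-(prop-1-yn-1-yloxy)-1-(trityloxy)hept-6-yne; 14 ethynylboronic acid pinacol ester
Product: 15 (2R)-4-methoxy-2,8-dimethyl-6-(4,4,5,5-tetramethyl-1,3,2-dioxaborolan-2-yl)-2-[2-(trityloxy)ethyl]chromane (C4 epimers)
Conditions: Cp*RuCl(cod) (10 mol %), 14 (3 equiv), ClCH2CH2Cl, 20 °C, 13 added over 6 h, Ar
Reagents that add atoms: none
Why: Proposed new method: oxidative cyclisation of the ynol ether and the terminal alkyne of 13 on the Cp*RuCl fragment (divalent ruthenium) should give a ruthenacycle fused to the forming pyran ring (bond C4a–C8a), after which 14 inserts and reductive elimination forms C5–C6 and C7–C8 and releases the arene; the closest known reaction type is the Cp*RuCl(cod)-catalysed [2+2+2] cyclotrimerisation of unsymmetrical tethered diynes with terminal alkynes and alkynylboronates, which has not been shown for a diyne whose tether oxygen sits on an alkyne carbon. The pyran ring closes as the six-membered ring annulated to the metallacycle (a 1,7-diyne closing through O1–C2–C3–C4, helped by the fully substituted C2 and the branched C4), and the benzene ring closes by the cycloaddition itself. No stereocentre is formed: C2 is a spectator and C4 stays an epimer mixture. The selectivity needed is boron on C6, and this catalyst places the substituent of a terminal alkyne meta to the substituted terminus of the diyne because 14 adds at the unsubstituted ruthenium-bound C5 with its boryl group turned away from the C8 methyl. Cross-coupling over homo-coupling is secured by excess 14 and slow addition of 13, the alkynes have no competing alkene at C2, and ambient temperature keeps the tertiary ynol ether from losing a ketene.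

Step 8
Reactants: 15 (2R)-4-methoxy-2,8-dimethyl-6-(4,4,5,5-tetramethyl-1,3,2-dioxaborolan-2-yl)-2-[2-(trityloxy)ethyl]chromane
Product: 16 (2R)-4-methoxy-2,8-dimethyl-2-[2-(trityloxy)ethyl]chroman-6-ol
Conditions: NaBO3·4H2O (3 equiv), THF/H2O, rt
Reagents that add atoms: sodium perborate, [Na+].[O-]OB=O
Why: Oxidation of the aryl boronate by perborate (aryl shift from boron to oxygen, then hydrolysis) gives the phenol under mild, weakly basic conditions that leave the trityl and benzylic methyl ethers intact.

Step 9
Reactants: 16 (2R)-4-methoxy-2,8-dimethyl-2-[2-(trityloxy)ethyl]chroman-6-ol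
Product: 17 (2R)-4-methoxy-2,8-dimethyl-6-(triisopropylsilyloxy)-2-[2-(trityloxy)ethyl]chromane
Conditions: TIPSCl, imidazole, DMF, rt
Reagents that add atoms: chlorotriisopropylsilane, CC(C)[Si](Cl)(C(C)C)C(C)C
Why: Silylation of the unhindered phenol masks the acidic OH for the organolithium step and gives an aryl silyl ether that survives the acid of steps 10 and 12.

Step 10
Reactants: 17 (2R)-4-methoxy-2,8-dimethyl-6-(triisopropylsilyloxy)-2-[2-(trityloxy)ethyl]chromane
Product: 18 2-[(2R)-4-methoxy-2,8-dimethyl-6-(triisopropylsilyloxy)chroman-2-yl]ethanol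
Conditions: camphorsulfonic acid (0.1 equiv), MeOH/CH2Cl2, 0 °C → rt
Reagents that add atoms: none
Why: Acid-catalysed solvolysis of the trityl ether in methanol (trityl cation captured as its methyl ether) runs under conditions too mild to ionise the benzylic C4 methyl ether, and any exchange at C4 in methanol would be degenerate.

Step 11
Reactants: 18 2-[(2R)-4-methoxy-2,8-dimethyl-6-(triisopropylsilyloxy)chroman-2-yl]ethanol
Product: 19 (2S)-2-(2-iodoethyl)-4-methoxy-2,8-dimethyl-6-(triisopropylsilyloxy)chromane
Conditions: I2, PPh3, imidazole, CH2Cl2, 0 °C → rt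
Reagents that add atoms: iodine, II
Why: Appel-type iodination (SN2 displacement of the primary alkoxyphosphonium by iodide) meets no other hydroxyl; the descriptor at C2 changes to S only because iodine raises the rank of the side arm, the geometry being unchanged.

Step 12
Reactants: 19 (2S)-2-(2-iodoethyl)-4-methoxy-2,8-dimethyl-6-(triisopropylsilyloxy)chromane
Product: 20 (2R)-2-(2-iodoethyl)-2,8-dimethyl-6-(triisopropylsilyloxy)-2H-chromene
Conditions: p-TsOH·H2O (0.1 equiv), 4 Å MS, toluene, 70 °C
Reagents that add atoms: none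
Why: Acid-catalysed E1 loss of methanol from the 4-methoxychroman (benzylic cation stabilised by the ortho ring oxygen O1, proton lost from C3) follows the pathway of the classical dehydration of chroman-4-ols to 2H-chromenes; with the side-arm oxygen already replaced by iodine nothing can trap the C4 cation, and both C4 epimers converge on one alkene.

Step 13
Reactants: 21 geranial; 22 allenylboronic acid pinacol ester
Product: 23 (4R,5E)-6,10-dimethylundeca-5,9-dien-1-yn-4-ol
Conditions: (R)-TRIP (5 mol %), 4 Å MS, toluene, −20 °C; aqueous work-up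
Reagents that add atoms: none
Why: Chiral phosphoric acid-catalysed propargylboration through a closed six-membered SE2' transition state gives only the homopropargylic alcohol; the catalyst must direct attack to the Re face of the formyl group of 21 to set 4R (the future C6'), which (R)-TRIP is expected to do by analogy with aryl and alkenyl aldehydes.

Step 14
Reactants: 23 (4R,5E)-6,10-dimethylundeca-5,9-dien-1-yn-4-ol
Product: 24 tert-butyl{[(4R,5E)-6,10-dimethylundeca-5,9-dien-1-yn-4-yl]oxy}dimethylsilane
Conditions: TBSCl, imidazole, DMF, rt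
Reagents that add atoms: tert-butyldimethylsilyl chloride, CC(C)(C)[Si](C)(C)Cl
Why: Standard silylation of a secondary alcohol, needed so that the allylic oxygen does not bind and ionise under the Lewis acidic carboalumination conditions.

Step 15
Reactants: 24 tert-butyl{[(4R,5E)-6,10-dimethylundeca-5,9-dien-1-yn-4-yl]oxy}dimethylsilane
Product: 26 tert-butyl{[(1E,4R,5E)-1-iodo-2,6,10-trimethylundeca-1,5,9-trien-4-yl]oxy}dimethylsilane, via alkenylalane 25 (not isolated)
Conditions: AlMe3 (2.5 equiv), Cp2ZrCl2 (0.25 equiv), H2O (1 equiv), CH2Cl2, −20 °C; then I2, THF, −30 → 0 °C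
Reagents that add atoms: trimethylaluminium, C[Al](C)C; iodine, II
Why: Negishi zirconium-catalysed carboalumination (water-accelerated variant) adds methyl and aluminium syn across the terminal alkyne with methyl on the internal carbon, and iodinolysis with retention gives the E-iodoalkene; the trisubstituted alkenes do not react.

Step 16
Reactants: 20 (2R)-2-(2-iodoethyl)-2,8-dimethyl-6-(triisopropylsilyloxy)-2H-chromene; 26 tert-butyl{[(1E,4R,5E)-1-iodo-2,6,10-trimethylundeca-1,5,9-trien-4-yl]oxy}dimethylsilane
Product: 29 (2R)-2-[(3E,6R,7E)-6-(tert-butyldimethylsilyloxy)-4,8,12-trimethyltrideca-3,7,11-trien-1-yl]-2,8-dimethyl-6-(triisopropylsilyloxy)-2H-chromene, via alkyllithium 27 (not isolated), via borate complex 28 (not isolated)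
Conditions: 20 (1.3 equiv), B-methoxy-9-BBN, t-BuLi, Et2O/THF, −78 °C → rt; then 26, PdCl2(dppf) (5 mol %), AsPh3, aq. Cs2CO3, DMF, rt
Reagents that add atoms: none
Why: B-alkyl Suzuki–Miyaura coupling: iodine–lithium exchange in the presence of B-methoxy-9-BBN gives the alkyl borate, whose primary alkyl group is transferred to the alkenylpalladium iodide with retention of the E geometry; no stereocentre is touched.

Step 17
Reactants: 29 (2R)-2-[(3E,6R,7E)-6-(tert-butyldimethylsilyloxy)-4,8,12-trimethyltrideca-3,7,11-trien-1-yl]-2,8-dimethyl-6-(triisopropylsilyloxy)-2H-chromene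
Product: 30 (2R)-2-[(3E,6R,7E)-6-hydroxy-4,8,12-trimethyltrideca-3,7,11-trien-1-yl]-2,8-dimethyl-2H-chromen-6-ol (CNP0322676.1)
Conditions: Bu4NF (3 equiv), THF, 0 °C → rt, degassed
Reagents that add atoms: none
Why: Fluoride cleaves the aryl triisopropylsilyl and the secondary tert-butyldimethylsilyl ether under conditions that leave the chromene, the trisubstituted alkenes and both stereocentres unchanged.

**Compound list**

1 | (R)-mevalonolactone | O=C1C[C@](C)(O)CCO1 | starting material
2 | (4R)-4-methyloxane-2,4-diol | OC1C[C@](C)(O)CCO1 | intermediate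
3 | (triisopropylsilyl)acetylene | C#C[Si](C(C)C)(C(C)C)C(C)C | starting material
4 | [(triisopropylsilyl)ethynyl]magnesium bromide | Br[Mg]C#C[Si](C(C)C)(C(C)C)C(C)C | intermediate (not isolated)
5 | (5R)-5-methyl-1-(triisopropylsilyl)hept-1-yne-3,5,7-triol | OCC[C@](O)(C)CC(O)C#C[Si](C(C)C)(C(C)C)C(C)C | intermediate
6 | (5R)-5-methyl-1-(triisopropylsilyl)-7-(trityloxy)hept-1-yne-3,5-diol | c1ccccc1C(c1ccccc1)(c1ccccc1)OCC[C@](O)(C)CC(O)C#C[Si](C(C)C)(C(C)C)C(C)C | intermediate
7 | (3R)-5-methoxy-3-methyl-7-(triisopropylsilyl)-1-(trityloxy)hept-6-yn-3-ol | c1ccccc1C(c1ccccc1)(c1ccccc1)OCC[C@](O)(C)CC(OC)C#C[Si](C(C)C)(C(C)C)C(C)C | intermediate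
8 | trichloroethylene | ClC=C(Cl)Cl | starting material
9 | dichloroacetylene | ClC#CCl | intermediate (not isolated)
10 | (3R)-3-[(E)-1,2-dichlorovinyloxy]-5-methoxy-3-methyl-7-(triisopropylsilyl)-1-(trityloxy)hept-6-yne | c1ccccc1C(c1ccccc1)(c1ccccc1)OCC[C@](O/C(Cl)=C\Cl)(C)CC(OC)C#C[Si](C(C)C)(C(C)C)C(C)C | intermediate (not isolated)
11 | (3R)-3-(lithioethynyloxy)-5-methoxy-3-methyl-7-(triisopropylsilyl)-1-(trityloxy)hept-6-yne | c1ccccc1C(c1ccccc1)(c1ccccc1)OCC[C@](OC#C[Li])(C)CC(OC)C#C[Si](C(C)C)(C(C)C)C(C)C | intermediate (not isolated)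
12 | (3R)-5-methoxy-3-methyl-3-(prop-1-yn-1-yloxy)-7-(triisopropylsilyl)-1-(trityloxy)hept-6-yne | c1ccccc1C(c1ccccc1)(c1ccccc1)OCC[C@](OC#CC)(C)CC(OC)C#C[Si](C(C)C)(C(C)C)C(C)C | intermediate
13 | (3R)-5-methoxy-3-methyl-3-(prop-1-yn-1-yloxy)-1-(trityloxy)hept-6-yne | c1ccccc1C(c1ccccc1)(c1ccccc1)OCC[C@](OC#CC)(C)CC(OC)C#C | intermediate
14 | ethynylboronic acid pinacol ester | C#CB1OC(C)(C)C(C)(C)O1 | starting material
15 | (2R)-4-methoxy-2,8-dimethyl-6-(4,4,5,5-tetramethyl-1,3,2-dioxaborolan-2-yl)-2-[2-(trityloxy)ethyl]chromane | c1ccccc1C(c1ccccc1)(c1ccccc1)OCC[C@]1(C)CC(OC)c2cc(B3OC(C)(C)C(C)(C)O3)cc(C)c2O1 | intermediate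
16 | (2R)-4-methoxy-2,8-dimethyl-2-[2-(trityloxy)ethyl]chroman-6-ol | c1ccccc1C(c1ccccc1)(c1ccccc1)OCC[C@]1(C)CC(OC)c2cc(O)cc(C)c2O1 | intermediate
17 | (2R)-4-methoxy-2,8-dimethyl-6-(triisopropylsilyloxy)-2-[2-(trityloxy)ethyl]chromane | c1ccccc1C(c1ccccc1)(c1ccccc1)OCC[C@]1(C)CC(OC)c2cc(O[Si](C(C)C)(C(C)C)C(C)C)cc(C)c2O1 | intermediate
18 | 2-[(2R)-4-methoxy-2,8-dimethyl-6-(triisopropylsilyloxy)chroman-2-yl]ethanol | OCC[C@]1(C)CC(OC)c2cc(O[Si](C(C)C)(C(C)C)C(C)C)cc(C)c2O1 | intermediate
19 | (2S)-2-(2-iodoethyl)-4-methoxy-2,8-dimethyl-6-(triisopropylsilyloxy)chromane | ICC[C@]1(C)CC(OC)c2cc(O[Si](C(C)C)(C(C)C)C(C)C)cc(C)c2O1 | intermediate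
20 | (2R)-2-(2-iodoethyl)-2,8-dimethyl-6-(triisopropylsilyloxy)-2H-chromene | ICC[C@]1(C)C=Cc2cc(O[Si](C(C)C)(C(C)C)C(C)C)cc(C)c2O1 | intermediate
21 | geranial | CC(C)=CCC/C(C)=C/C=O | starting material
22 | allenylboronic acid pinacol ester | C=C=CB1OC(C)(C)C(C)(C)O1 | starting material
23 | (4R,5E)-6,10-dimethylundeca-5,9-dien-1-yn-4-ol | C#CC[C@@H](O)/C=C(C)/CCC=C(C)C | intermediate
24 | tert-butyl{[(4R,5E)-6,10-dimethylundeca-5,9-dien-1-yn-4-yl]oxy}dimethylsilane | C#CC[C@@H](O[Si](C)(C)C(C)(C)C)/C=C(C)/CCC=C(C)C | intermediate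
25 | [(1E,4R,5E)-4-(tert-butyldimethylsilyloxy)-2,6,10-trimethylundeca-1,5,9-trien-1-yl]dimethylalane | C[Al](C)/C=C(\C)C[C@@H](O[Si](C)(C)C(C)(C)C)/C=C(C)/CCC=C(C)C | intermediate (not isolated)
26 | tert-butyl{[(1E,4R,5E)-1-iodo-2,6,10-trimethylundeca-1,5,9-trien-4-yl]oxy}dimethylsilane | I/C=C(\C)C[C@@H](O[Si](C)(C)C(C)(C)C)/C=C(C)/CCC=C(C)C | intermediate
27 | {2-[(2R)-2,8-dimethyl-6-(triisopropylsilyloxy)-2H-chromen-2-yl]ethyl}lithium | [Li]CC[C@]1(C)C=Cc2cc(O[Si](C(C)C)(C(C)C)C(C)C)cc(C)c2O1 | intermediate (not isolated)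
28 | lithium B-{2-[(2R)-2,8-dimethyl-6-(triisopropylsilyloxy)-2H-chromen-2-yl]ethyl}-B-methoxy-9-borabicyclo[3.3.1]nonan-9-uide | [Li+].CO[B-]1(CC[C@]2(C)C=Cc3cc(O[Si](C(C)C)(C(C)C)C(C)C)cc(C)c3O2)C2CCCC1CCC2 | intermediate (not isolated)
29 | (2R)-2-[(3E,6R,7E)-6-(tert-butyldimethylsilyloxy)-4,8,12-trimethyltrideca-3,7,11-trien-1-yl]-2,8-dimethyl-6-(triisopropylsilyloxy)-2H-chromene | CC(C)=CCC/C(C)=C/[C@H](O[Si](C)(C)C(C)(C)C)C/C(C)=C/CC[C@]1(C)C=Cc2cc(O[Si](C(C)C)(C(C)C)C(C)C)cc(C)c2O1 | intermediate
30 | (2R)-2-[(3E,6R,7E)-6-hydroxy-4,8,12-trimethyltrideca-3,7,11-trien-1-yl]-2,8-dimethyl-2H-chromen-6-ol | CC(C)=CCC/C(C)=C/[C@H](O)C/C(C)=C/CC[C@]1(C)C=Cc2cc(O)cc(C)c2O1 | target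

**Step count**

Total: 17 steps. Longest linear sequence: 14 steps (steps 1–12, 16, 17). The side-chain fragment takes steps 13–15.

**Steps most likely to fail, with fallbacks**

Step 7 (proposed new method). What may go wrong:
- loss of the ynol ether by retro-ene ketene extrusion or hydration before it enters the metallacycle;
- slow closure of the six-membered tether, so that homo-coupling of the diyne or trimerisation of 14 takes over;
- insertion of the boryl alkyne in the wrong orientation.

Fallback (known chemistry, sets out from 2, comes back at 17): the arene is bought rather than built, and O1–C8a is closed by palladium-catalysed intramolecular etherification of the tertiary alcohol with an aryl bromide, which again leaves the C2–O bond intact. Silylation of 3-bromo-5-methylphenol (TIPSCl, imidazole, DMF) gives (3-bromo-5-methylphenoxy)triisopropylsilane F1. Its Grignard reagent (Mg, THF), used in excess, opens lactol 2 to the benzylic triol (3R)-3-methyl-1-[3-methyl-5-(triisopropylsilyloxy)phenyl]pentane-1,3,5-triol F2. Tritylation of the primary hydroxyl (TrCl, Et3N, DMAP) gives the trityl ether diol F3, and methylation of the secondary benzylic hydroxyl (NaH, one equivalent, MeI) gives the methoxy tertiary alcohol F4. NBS in MeCN at 0 °C should brominate para to the silyloxy group, at the ring carbon between the methyl group and the side chain, to give the aryl bromide F5. Pd(OAc)2, 2-(di-tert-butylphosphino)-1,1'-binaphthyl and Cs2CO3 in toluene at 80 °C then close the pyran ring and deliver 17, from which step 10 follows.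

Step 5. What may go wrong: sluggish addition of the hindered tertiary potassium alkoxide to dichloroacetylene, and competing deprotonation at the propargylic C–H next to the methoxy group by n-BuLi.

Fallback (sets out from 7, comes back at 12): the ynol ether is made from a formate instead of from the alkoxide. Acetic formic anhydride and pyridine convert 7 into the formate F6. Dibromomethylenation of the formyl group (CBr4, PPh3, CH2Cl2) gives the 2,2-dibromovinyl ether F7. n-BuLi (2.2 equiv, THF, −78 °C) followed by MeI/HMPA gives 12.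

Step 13. What may go wrong: poor facial selectivity of the acid-catalysed propargylboration on a β,β-disubstituted enal, or the opposite sense of induction.

Fallback (sets out from 21, comes back at 23): the stereocentre is set by resolution. Zinc-mediated Barbier addition of propargyl bromide (Zn, THF/aq. NH4Cl) to 21 gives the racemic alcohol (5E)-6,10-dimethylundeca-5,9-dien-1-yn-4-ol F8. Candida antarctica lipase B with vinyl acetate in hexane should acylate the R enantiomer (the dienyl group as the large and the propargyl group as the medium substituent) to the acetate (4R,5E)-6,10-dimethylundeca-5,9-dien-1-yn-4-yl acetate F9, which is separated from the unreacted S alcohol. K2CO3 in MeOH then gives 23.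

Further compounds
F1 | step 7 | (3-bromo-5-methylphenoxy)triisopropylsilane | Cc1cc(Br)cc(O[Si](C(C)C)(C(C)C)C(C)C)c1
F2 | step 7 | (3R)-3-methyl-1-[3-methyl-5-(triisopropylsilyloxy)phenyl]pentane-1,3,5-triol | OCC[C@](O)(C)CC(O)c1cc(C)cc(O[Si](C(C)C)(C(C)C)C(C)C)c1
F3 | step 7 | (3R)-3-methyl-1-[3-methyl-5-(triisopropylsilyloxy)phenyl]-5-(trityloxy)pentane-1,3-diol | c1ccccc1C(c1ccccc1)(c1ccccc1)OCC[C@](O)(C)CC(O)c1cc(C)cc(O[Si](C(C)C)(C(C)C)C(C)C)c1
F4 | step 7 | (3R)-5-methoxy-3-methyl-5-[3-methyl-5-(triisopropylsilyloxy)phenyl]-1-(trityloxy)pentan-3-ol | c1ccccc1C(c1ccccc1)(c1ccccc1)OCC[C@](O)(C)CC(OC)c1cc(C)cc(O[Si](C(C)C)(C(C)C)C(C)C)c1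
F5 | step 7 | (3R)-5-[2-bromo-3-methyl-5-(triisopropylsilyloxy)phenyl]-5-methoxy-3-methyl-1-(trityloxy)pentan-3-ol | c1ccccc1C(c1ccccc1)(c1ccccc1)OCC[C@](O)(C)CC(OC)c1cc(O[Si](C(C)C)(C(C)C)C(C)C)cc(C)c1Br
F6 | step 5 | (3R)-5-methoxy-3-methyl-7-(triisopropylsilyl)-1-(trityloxy)hept-6-yn-3-yl formate | c1ccccc1C(c1ccccc1)(c1ccccc1)OCC[C@](OC=O)(C)CC(OC)C#C[Si](C(C)C)(C(C)C)C(C)C
F7 | step 5 | (3R)-3-(2,2-dibromovinyloxy)-5-methoxy-3-methyl-7-(triisopropylsilyl)-1-(trityloxy)hept-6-yne | c1ccccc1C(c1ccccc1)(c1ccccc1)OCC[C@](OC=C(Br)Br)(C)CC(OC)C#C[Si](C(C)C)(C(C)C)C(C)C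
F8 | step 13 | (5E)-6,10-dimethylundeca-5,9-dien-1-yn-4-ol (racemic) | C#CCC(O)/C=C(C)/CCC=C(C)C
F9 | step 13 | (4R,5E)-6,10-dimethylundeca-5,9-dien-1-yn-4-yl acetate | C#CC[C@@H](OC(C)=O)/C=C(C)/CCC=C(C)C
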